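Ring C is cut at O1–C2 and C4–C4a. This divides kushenol R into ring A, a 2-lavandulyl-5-methoxyresorcinol, and a 2-hydroxycinnamoyl unit (C2–C3–C4 plus ring B). The two halves are first joined through the wrong atom as aryl cinnamate 19, an isomer of the silylated target. One operation then shifts the acyl group from oxygen to carbon (photo-Fries rearrangement). The released phenol closes ring C by a catalyst-controlled oxa-Michael addition that sets C2. The step exploits the local symmetry of ring A: both free ring carbons (future C4a and C6) lie between C5–OMe and a C–OH, so ortho and para migration converge on one chalcone.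

Key step: step 10

Remark: flavanone numbering (O1, C2, C3, C4, C4a, C5 to C8, C8a, ring B primed) is used for all late compounds.

Assumption: the sense of induction at C2 is taken from intermolecular conjugate additions to chalcones with the same catalyst family, where the quinidine-derived thiourea sends the nucleophile to the Si face of the β-carbon; should the ring closure show the opposite sense, the pseudoenantiomeric quinine-derived thiourea replaces it with no other change.

Step 1
Reactants: 1 (S)-4-benzyl-1,3-oxazolidin-2-one; 2 3-methylbut-2-enoyl chloride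
Product: 4 (S)-4-benzyl-3-(3-methylbut-2-enoyl)-1,3-oxazolidin-2-one, via N-lithio oxazolidinone 3 (not isolated)
Conditions: n-BuLi, THF, −78 °C; then 2, −78 → 0 °C
Reagents that add atoms: none
Why: N-acylation of a lithiated oxazolidinone with an acid chloride (standard loading of an Evans auxiliary), in which the absence of a tertiary amine avoids vinylketene formation and deconjugation of 2.

Step 2
Reactants: 4 (S)-4-benzyl-3-(3-methylbut-2-enoyl)-1,3-oxazolidin-2-one; 5 1-bromo-3-methylbut-2-ene (prenyl bromide)
Product: 7 (S)-4-benzyl-3-[(2S)-5-methyl-2-(prop-1-en-2-yl)hex-4-enoyl]-1,3-oxazolidin-2-one, via sodium dienolate 6 (not isolated)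
Conditions: NaN(SiMe3)2, THF, −78 °C; then 5, −78 → −30 °C
Reagents that add atoms: none
Why: Deconjugative Evans alkylation: γ-deprotonation gives the sodium-chelated (Z)-dienolate 6, which reacts at Cα with the allylic bromide on the face opposite the benzyl group of the (S)-auxiliary and thereby sets the (2S) centre that becomes the lavandulyl stereocentre.

Step 3
Reactants: 7 (S)-4-benzyl-3-[(2S)-5-methyl-2-(prop-1-en-2-yl)hex-4-enoyl]-1,3-oxazolidin-2-one
Product: 8 (S)-lavandulol, (2S)-5-methyl-2-(prop-1-en-2-yl)hex-4-en-1-ol
Conditions: LiBH4, Et2O/THF, 0 °C → rt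
Reagents that add atoms: none
Why: Reductive cleavage of the N-acyl oxazolidinone by borohydride attacks only the exocyclic carbonyl and needs no base, so the epimerisable α-centre and both alkenes stay untouched.

Step 4
Reactants: 8 (S)-lavandulol
Product: 9 (S)-lavandulyl iodide, (2S)-1-iodo-5-methyl-2-(prop-1-en-2-yl)hex-4-ene
Conditions: I2, PPh3, imidazole, CH2Cl2, 0 °C → rt
Reagents that add atoms: iodine, II
Why: Appel iodination proceeds by SN2 displacement at the primary carbon under nearly neutral conditions, so the adjacent stereocentre is not involved.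

Step 5
Reactants: 10 5-methoxybenzene-1,3-diol (5-methoxyresorcinol)
Product: 11 1-methoxy-3,5-bis(methoxymethoxy)benzene
Conditions: MOMCl, i-Pr2NEt, CH2Cl2, 0 °C → rt
Reagents that add atoms: chloromethyl methyl ether, COCCl
Why: O-alkylation of both phenols with an α-chloro ether (acetal protection) installs the two chelating groups that direct the metalation in step 6.

Step 6
Reactants: 11 1-methoxy-3,5-bis(methoxymethoxy)benzene (2.2 equiv); 9 (S)-lavandulyl iodide
Product: 14 5-methoxy-1,3-bis(methoxymethoxy)-2-[(2R)-5-methyl-2-(prop-1-en-2-yl)hex-4-en-1-yl]benzene, via aryllithium 12 (not isolated), via diarylcuprate 13 (not isolated)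
Conditions: n-BuLi, THF, 0 °C; CuI (0.5 equiv per aryllithium), −30 °C; then 9, −30 °C → rt; NH4Cl work-up
Reagents that add atoms: none
Why: Directed ortho-metalation takes place at the carbon between the two chelating OMOM groups, and the derived Gilman diarylcuprate substitutes the primary iodide by oxidative addition/reductive elimination instead of acting as a base, the stereocentre being untouched (its descriptor changes from S to R only through the CIP priorities).

Step 7
Reactants: 14 5-methoxy-1,3-bis(methoxymethoxy)-2-[(2R)-lavandulyl]benzene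
Product: 15 5-methoxy-2-[(2R)-5-methyl-2-(prop-1-en-2-yl)hex-4-en-1-yl]benzene-1,3-diol
Conditions: HCl (3 M aq), MeOH, 40 °C
Reagents that add atoms: none
Why: Acid-catalysed acetal exchange with methanol removes aryl MOM ethers under conditions that prenylated and lavandulylated phenols are known to tolerate when acid strength and temperature are kept low.

Step 8
Reactants: 16 (E)-2-hydroxycinnamic acid (trans-o-coumaric acid)
Product: 18 (E)-3-[2-(tert-butyldimethylsilyloxy)phenyl]acrylic acid, via bis-silyl derivative 17 (not isolated)
Conditions: TBSCl (2.3 equiv), imidazole, DMF, rt; then AcOH/THF/H2O, rt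
Reagents that add atoms: tert-butyldimethylsilyl chloride, CC(C)(C)[Si](C)(C)Cl
Why: Exhaustive silylation followed by selective hydrolysis works because a silyl ester is far more labile to aqueous acid than an aryl silyl ether, and the E-alkene cannot lactonise.

Step 9
Reactants: 15 5-methoxy-2-[(2R)-lavandulyl]benzene-1,3-diol; 18 (E)-3-[2-(tert-butyldimethylsilyloxy)phenyl]acrylic acid
Product: 19 3-hydroxy-5-methoxy-2-[(2R)-lavandulyl]phenyl (E)-3-[2-(tert-butyldimethylsilyloxy)phenyl]acrylate (monoester)
Conditions: DCC, DMAP (10 mol %), CH2Cl2, 0 °C; 18 (0.8 equiv) added slowly to 15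
Reagents that add atoms: none
Why: Steglich esterification; the two OH groups of 15 are interchanged by rotation about the aryl–CH2 bond and give the same monoester, so only double acylation has to be limited, which the deficit and slow addition of 18 should do (unreacted 15 is recovered).

Step 10
Reactants: 19 monoester
Product: 21 (2S)-2'-O-(tert-butyldimethylsilyl)kushenol R, via chalcone 20 (not isolated)
Conditions: hν (medium-pressure mercury lamp, λ ≥ 280 nm), degassed PhCF3 (5 mM), 15 °C; lamp off, concentrated to 0.1 M; 1-[3,5-bis(trifluoromethyl)phenyl]-3-[(9R)-6'-methoxycinchonan-9-yl]thiourea (quinidine-derived, 20 mol %), −10 °C, dark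
Reagents that add atoms: none
Why: Light cleaves the O1–acyl bond of 19 homolytically to a solvent-caged aryloxyl/cinnamoyl radical pair, which recombines at a free carbon of ring A and rearomatises to 2'-hydroxychalcone 20 (C4–C4a), and in the dark the bifunctional amine-thiourea then adds the released O1–H to the enone (O1–C2). The closest known reaction types are the photo-Fries rearrangement of hydroxyphenyl cinnamates to 2'-hydroxychalcones and flavanones and the cinchona-thiourea-catalysed enantioselective cyclisation of 2'-hydroxychalcones, here run in one flask. Ring C closes in a 6-endo-trig intramolecular oxa-Michael addition. C2 is controlled by the catalyst: the thiourea binds the C4 carbonyl, the quinuclidine nitrogen takes the O1–H proton, and the C8/C9 array of the alkaloid exposes the Si face of C2, which gives 2S, while the remote lavandulyl centre should have no say. Site selectivity is secured by ring A itself, since ortho and para recombination both place the acyl group between OMe and OH and give the same chalcone, the other ortho carbon is blocked by the lavandulyl CH2, and only one OH neighbours the new ketone. The aryl silyl ether prevents the E-to-Z photolactonisation to coumarin that a free 2-hydroxycinnamate would suffer, the neutral degassed medium spares both lavandulyl alkenes, and the twist imposed by the 6'-OMe group (as in the xanthohumol to isoxanthohumol isomerisation) makes closure downhill, so that low temperature should keep it under kinetic control.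

Step 11
Reactants: 21 (2S)-2'-O-(tert-butyldimethylsilyl)kushenol R
Product: 22 kushenol R, (2S)-7-hydroxy-2-(2-hydroxyphenyl)-5-methoxy-8-[(2R)-5-methyl-2-(prop-1-en-2-yl)hex-4-en-1-yl]chroman-4-one
Conditions: Et3N·3HF, THF, 0 °C → rt
Reagents that add atoms: none
Why: Fluoride cleaves the aryl silyl ether through pentacoordinate silicon, and the weakly acidic amine–HF medium avoids the base-induced retro-oxa-Michael opening of ring C that would epimerise C2.

Compound list

1 | (S)-4-benzyl-1,3-oxazolidin-2-one | O=C1N[C@@H](Cc2ccccc2)CO1 | starting material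
2 | 3-methylbut-2-enoyl chloride | CC(C)=CC(=O)Cl | starting material
3 | N-lithio-(S)-4-benzyl-1,3-oxazolidin-2-one | [Li]N1C(=O)OC[C@@H]1Cc1ccccc1 | intermediate
4 | (S)-4-benzyl-3-(3-methylbut-2-enoyl)-1,3-oxazolidin-2-one | CC(C)=CC(=O)N1C(=O)OC[C@@H]1Cc1ccccc1 | intermediate
5 | 1-bromo-3-methylbut-2-ene (prenyl bromide) | CC(C)=CCBr | starting material
6 | sodium (Z)-dienolate of 4 | [Na+].C=C(C)/C=C(\[O-])N1C(=O)OC[C@@H]1Cc1ccccc1 | intermediate
7 | (S)-4-benzyl-3-[(2S)-5-methyl-2-(prop-1-en-2-yl)hex-4-enoyl]-1,3-oxazolidin-2-one | C=C(C)[C@H](CC=C(C)C)C(=O)N1C(=O)OC[C@@H]1Cc1ccccc1 | intermediate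
8 | (S)-lavandulol | C=C(C)[C@H](CC=C(C)C)CO | intermediate
9 | (S)-lavandulyl iodide | C=C(C)[C@H](CC=C(C)C)CI | intermediate
10 | 5-methoxybenzene-1,3-diol | COc1cc(O)cc(O)c1 | starting material
11 | 1-methoxy-3,5-bis(methoxymethoxy)benzene | COCOc1cc(OC)cc(OCOC)c1 | intermediate
12 | [4-methoxy-2,6-bis(methoxymethoxy)phenyl]lithium | [Li]c1c(OCOC)cc(OC)cc1OCOC | intermediate
13 | lithium bis[4-methoxy-2,6-bis(methoxymethoxy)phenyl]cuprate | [Li+].COCOc1cc(OC)cc(OCOC)c1[Cu-]c1c(OCOC)cc(OC)cc1OCOC | intermediate
14 | 5-methoxy-1,3-bis(methoxymethoxy)-2-[(2R)-lavandulyl]benzene | C=C(C)[C@H](CC=C(C)C)Cc1c(OCOC)cc(OC)cc1OCOC | intermediate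
15 | 5-methoxy-2-[(2R)-lavandulyl]benzene-1,3-diol | C=C(C)[C@H](CC=C(C)C)Cc1c(O)cc(OC)cc1O | intermediate
16 | (E)-2-hydroxycinnamic acid | O=C(O)/C=C/c1ccccc1O | starting material
17 | tert-butyldimethylsilyl (E)-3-[2-(tert-butyldimethylsilyloxy)phenyl]acrylate | CC(C)(C)[Si](C)(C)OC(=O)/C=C/c1ccccc1O[Si](C)(C)C(C)(C)C | intermediate
18 | (E)-3-[2-(tert-butyldimethylsilyloxy)phenyl]acrylic acid | O=C(O)/C=C/c1ccccc1O[Si](C)(C)C(C)(C)C | intermediate
19 | 3-hydroxy-5-methoxy-2-[(2R)-lavandulyl]phenyl (E)-3-[2-(tert-butyldimethylsilyloxy)phenyl]acrylate | C=C(C)[C@H](CC=C(C)C)Cc1c(O)cc(OC)cc1OC(=O)/C=C/c1ccccc1O[Si](C)(C)C(C)(C)C | intermediate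
20 | (E)-2',4'-dihydroxy-6'-methoxy-3'-[(2R)-lavandulyl]-2-(tert-butyldimethylsilyloxy)chalcone | C=C(C)[C@H](CC=C(C)C)Cc1c(O)cc(OC)c(C(=O)/C=C/c2ccccc2O[Si](C)(C)C(C)(C)C)c1O | intermediate
21 | (2S)-2'-O-(tert-butyldimethylsilyl)kushenol R | C=C(C)[C@H](CC=C(C)C)Cc1c(O)cc(OC)c2c1O[C@H](c1ccccc1O[Si](C)(C)C(C)(C)C)CC2=O | intermediate
22 | kushenol R | C=C(C)[C@H](CC=C(C)C)Cc1c(O)cc(OC)c2c1O[C@H](c1ccccc1O)CC2=O | target

Total step count: 11. Longest linear sequence: 9 (steps 1, 2, 3, 4, 6, 7, 9, 10, 11).

Steps most likely to fail

Step 10.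
- The acyl shift may lose material through escape of the radical pair from the solvent cage, E/Z isomerisation and [2+2] consumption of the cinnamate.
- Light-driven closure of the chalcone before the catalyst is added would occur without facial control.
- The free 7-OH may compete for the catalyst and weaken facial selectivity.

The fallback sets out from diol 15 and acid 18 and comes back at 21.
- Acid 18 is converted with 1-chloro-N,N,2-trimethylprop-1-en-1-amine (CH2Cl2, 0 °C, neutral) into (E)-3-[2-(tert-butyldimethylsilyloxy)phenyl]acryloyl chloride F1.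
- Diol 15 is converted with EtMgBr (2 equiv, Et2O then toluene) into its bis(bromomagnesium) phenolate F2.
- F2 is C-acylated by F1 at the carbon ortho to O–Mg inside the magnesium chelate (thermal ortho-selective acylation of aryloxymagnesium bromides). After NH4Cl work-up this gives chalcone 20, now isolated and purified.
- Closure with Et3N in MeOH at 40 °C, without facial control, gives 21 together with the (2R)-epimer of 21 F3.
- The two are diastereomers and are separated by preparative HPLC. F3 is returned to the same basic medium, where it re-equilibrates through 20.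

Step 6.
- Substitution at the β-branched primary carbon may be slow.
- Elimination towards the conjugated diene may compete.
- Part of the metalation may occur at the carbon between OMOM and OMe.

The fallback sets out from 11 (through aryllithium 12) and 9 and comes back at 14.
- Aryllithium 12 is quenched with I2 to 2-iodo-5-methoxy-1,3-bis(methoxymethoxy)benzene F4, which is freed from any regioisomer by crystallisation or chromatography.
- Iodide 9 is converted with zinc dust and LiCl in THF into (S)-lavandulylzinc iodide F5.
- A Negishi coupling of F4 and F5 with Pd(OAc)2 and SPhos in THF at 40 °C forms the aryl–CH2 bond with reversed polarity.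

Step 7.
- The liberated phenol may add to the isopropenyl or prenyl double bond under acid, which would form a chroman.

The fallback sets out from 10 (and 9) and comes back at 15. It replaces the acid-labile protecting group with a fluoride-labile one.
- Diol 10 is converted with SEMCl and i-Pr2NEt into 1-methoxy-3,5-bis{[2-(trimethylsilyl)ethoxy]methoxy}benzene F6.
- F6 is lithiated with n-BuLi to the aryllithium F7 and converted with CuI into the diarylcuprate F8.
- F8 is alkylated with 9 as in step 6 to give the lavandulyl bis-SEM arene F9.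
- Bu4NF in THF/DMPU at 80 °C then releases 15 without any acid.

Further compounds

F1 | step 10 | (E)-3-[2-(tert-butyldimethylsilyloxy)phenyl]acryloyl chloride | O=C(Cl)/C=C/c1ccccc1O[Si](C)(C)C(C)(C)C
F2 | step 10 | bis(bromomagnesium) phenolate of 15 | C=C(C)[C@H](CC=C(C)C)Cc1c(O[Mg]Br)cc(OC)cc1O[Mg]Br
F3 | step 10 | (2R)-epimer of 21 | C=C(C)[C@H](CC=C(C)C)Cc1c(O)cc(OC)c2c1O[C@@H](c1ccccc1O[Si](C)(C)C(C)(C)C)CC2=O
F4 | step 6 | 2-iodo-5-methoxy-1,3-bis(methoxymethoxy)benzene | COCOc1cc(OC)cc(OCOC)c1I
F5 | step 6 | (S)-lavandulylzinc iodide | C=C(C)[C@H](CC=C(C)C)C[Zn]I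
F6 | step 7 | 1-methoxy-3,5-bis{[2-(trimethylsilyl)ethoxy]methoxy}benzene | COc1cc(OCOCC[Si](C)(C)C)cc(OCOCC[Si](C)(C)C)c1
F7 | step 7 | (4-methoxy-2,6-bis{[2-(trimethylsilyl)ethoxy]methoxy}phenyl)lithium | [Li]c1c(OCOCC[Si](C)(C)C)cc(OC)cc1OCOCC[Si](C)(C)C
F8 | step 7 | lithium bis(4-methoxy-2,6-bis{[2-(trimethylsilyl)ethoxy]methoxy}phenyl)cuprate | [Li+].COc1cc(OCOCC[Si](C)(C)C)c([Cu-]c2c(OCOCC[Si](C)(C)C)cc(OC)cc2OCOCC[Si](C)(C)C)c(OCOCC[Si](C)(C)C)c1
F9 | step 7 | 5-methoxy-2-[(2R)-lavandulyl]-1,3-bis{[2-(trimethylsilyl)ethoxy]methoxy}benzene | C=C(C)[C@H](CC=C(C)C)Cc1c(OCOCC[Si](C)(C)C)cc(OC)cc1OCOCC[Si](C)(C)C
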